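A direct plan would make aspidinol A1 (butanoylation, then mono-O-methylation of 2-methylphloroglucinol) and 2,4,6-trihydroxy-3-methylacetophenone A2, and would join their single free ring positions with formaldehyde.
Its weakest step would be this bridging: both partners are phloroglucinol nucleophiles of like reactivity, so the homodimers A3 and A4 would form beside the cross product, and the three polyphenols would be hard to separate.
Staging the bridging would not help: the hydroxymethyl derivative A5 of A1 would alkylate unreacted A1 to A3 as fast as it formed.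
The bridge would also stay labile under the condensation conditions (retro-Friedel–Crafts exchange through quinone methides), so even the cross product would scramble.

The route rests on the biogenetic disconnection of ring B, the acetyl-bearing ring (C1' carries the bridge, C3' the methyl, C5' the acetyl). Its oxygenated carbons C2', C4' and C6' alternate with carbon-substituted ones, the pattern of a folded tetraketide, so the C5'–C6' bond is cut and the ring unfolds into a 3,5,7-trioxooctanoate, stored as a 4-hydroxy-2-pyrone that already carries the ring A benzyl group. In one operation Mg(OMe)2 would open the pyrone and close the hexasubstituted ring by Claisen condensation. Ring B never exists as a free nucleophile, so the bridge, drawn from a ring A aldehyde, can form only in the cross sense and has no partner to exchange with.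

Key step: step 8

Remark: 1,3-dicarbonyl compounds are drawn as one tautomer each but would be keto–enol mixtures; the sp3 centres of 5, 10, 16 and 17 are racemic or labile and vanish on the way to the achiral target, so no stereocontrol is needed.

Step 1
Reactants: 1 2-methylphloroglucinol (2-methylbenzene-1,3,5-triol); 2 butanoic acid
Product: 3 1-(2,4,6-trihydroxy-3-methylphenyl)butan-1-one
Conditions: BF3·OEt2, 80 °C; then aq NaOAc, rt
Reagents that add atoms: none
Why: Friedel–Crafts C-acylation of the electron-rich triol promoted by BF3, in which the two free ring positions of 1 are equivalent and the first acyl group deactivates the ring against a second.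

Step 2
Reactants: 3 1-(2,4,6-trihydroxy-3-methylphenyl)butan-1-one
Product: 4 1-(2,6-dihydroxy-4-methoxy-3-methylphenyl)butan-1-one (aspidinol)
Conditions: Me2SO4 (1.0 equiv), K2CO3 (1.0 equiv), acetone, 0 °C to rt
Reagents that add atoms: dimethyl sulfate, COS(=O)(=O)OC
Why: Williamson O-methylation under limiting base, which should select the hydroxyl para to the carbonyl because it is the most acidic and is not hydrogen-bonded to the ketone.

Step 3
Reactants: 4 1-(2,6-dihydroxy-4-methoxy-3-methylphenyl)butan-1-one
Product: 6 3-butanoyl-2,4-dihydroxy-6-methoxy-5-methylbenzaldehyde, via α-chloro ether 5 (not isolated)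
Conditions: Cl2CHOMe, TiCl4, CH2Cl2, −10 to 0 °C; then aq HCl
Reagents that add atoms: dichloromethyl methyl ether, COC(Cl)Cl; water, O
Why: Rieche formylation, an electrophilic aromatic substitution directed by the titanium phenoxide to the only free ring position, which lies ortho to a hydroxyl group; the α-chloro ether 5 is hydrolysed to the aldehyde on work-up.

Step 4
Reactants: 7 methyl 3-oxopentanoate; 8 N-methoxy-N-methylacetamide
Product: 10 methyl 4-methyl-3,5-dioxohexanoate, via dilithium dianion 9 (not isolated)
Conditions: LiN(iPr)2 (2.1 equiv), THF, 0 °C; then 8, −78 to 0 °C; aq HCl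
Reagents that add atoms: none
Why: Claisen-type γ-acylation of a β-keto ester dianion, which reacts at its more basic terminal carbanion, with a Weinreb amide whose chelated tetrahedral adduct survives until work-up and so prevents proton transfer and double addition; the new centre is racemic and labile.

Step 5
Reactants: 10 methyl 4-methyl-3,5-dioxohexanoate
Product: 11 4-hydroxy-5,6-dimethyl-2H-pyran-2-one
Conditions: DBU (1.2 equiv), toluene, reflux; then aq HCl
Reagents that add atoms: none
Why: Base-mediated lactonisation of a 3,5-dioxo ester, in which the enolate oxygen of the C5 ketone attacks the ester carbonyl (6-exo-trig acyl substitution) and loss of methanol gives the 4-hydroxy-2-pyrone, a vinylogous acid whose salt formation drives the closure.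

Step 6
Reactants: 11 4-hydroxy-5,6-dimethyl-2H-pyran-2-one; 8 N-methoxy-N-methylacetamide
Product: 13 4-hydroxy-5-methyl-6-(2-oxopropyl)-2H-pyran-2-one, via dilithium dianion 12 (not isolated)
Conditions: LiN(iPr)2 (2.2 equiv), THF, −78 to −20 °C; then 8, −78 to 0 °C; aq HCl
Reagents that add atoms: none
Why: Acylation of a pyrone dianion in a Weinreb ketone synthesis: after the hydroxyl, the C6 methyl is deprotonated because its anion is conjugated through C5=C6 with the pyronate whereas the C5 methyl is cross-conjugated, and the carbanion, not the delocalised oxygen, attacks the amide.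

Step 7
Reactants: 6 3-butanoyl-2,4-dihydroxy-6-methoxy-5-methylbenzaldehyde; 13 4-hydroxy-5-methyl-6-(2-oxopropyl)-2H-pyran-2-one
Product: 15 3-[(3-butanoyl-2,4-dihydroxy-6-methoxy-5-methylphenyl)methyl]-4-hydroxy-5-methyl-6-(2-oxopropyl)-2H-pyran-2-one, via Knoevenagel adduct 14 (not isolated)
Conditions: diethyl 2,6-dimethyl-1,4-dihydropyridine-3,5-dicarboxylate (Hantzsch ester, 1.1 equiv), L-proline (20 mol %), EtOH–CH2Cl2, 25 to 40 °C
Reagents that add atoms: none
Why: Three-component reductive alkylation, in which proline-catalysed Knoevenagel condensation at C3, the only nucleophilic ring carbon of the vinylogous acid 13, gives the highly electrophilic alkylidene dione 14, to which the Hantzsch ester should transfer hydride in a conjugate sense faster than a second pyrone can add, while the ketones are left alone.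

Step 8
Reactants: 15 3-[(3-butanoyl-2,4-dihydroxy-6-methoxy-5-methylphenyl)methyl]-4-hydroxy-5-methyl-6-(2-oxopropyl)-2H-pyran-2-one
Product: 18 1-[3-[(3-acetyl-2,4,6-trihydroxy-5-methylphenyl)methyl]-2,6-dihydroxy-4-methoxy-5-methylphenyl]butan-1-one (CNP0258463.0), via methyl ester 16 (not isolated), via cyclohexanetrione 17 (not isolated)
Conditions: Mg(OMe)2 (6 equiv), MeOH, 25 to 60 °C; then cold 1 M aq HCl
Reagents that add atoms: none
Why: Methoxide (or the neighbouring ring A phenoxide ortho to the bridge, through a six-membered transition state) should open the magnesium pyronate at its lactone carbonyl to the chelated triketo ester 16, whose most acidic carbon, C6 of the chain (the future C5', between two ketones), then attacks the ester carbon C1 (the future C6') in a Claisen condensation; loss of methoxide gives trione 17, which enolises irreversibly to the phloroglucinol. The closest known reaction type is the Mg(OMe)2-mediated Claisen cyclisation of 3,5,7-trioxo esters and of 6-(2-oxoalkyl)-4-hydroxy-2-pyrones to acylphloroglucinols. Ring B is the only ring closed, by a 6-exo-trig acyl substitution that forms the C5'–C6' bond alone. No stereocentre is set, since the labile centres C1' and C3' of 16 and 17 become sp2 on aromatisation. The selectivity needed is the mode of folding, and the substrate secures it: the competing aldol closure from C1' onto the acetyl carbonyl would create a quaternary carbon that cannot aromatise and should revert, the terminal methyl and the butanoyl CH2 are far less acidic than C5', and O-acylation only returns a pyrone that re-enters the sequence. Magnesium chelation of every 1,3-dicarbonyl unit as its enolate should also guard the chain against retro-Claisen cleavage.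

**Compound list**

1 | 2-methylphloroglucinol (2-methylbenzene-1,3,5-triol) | Cc1c(O)cc(O)cc1O | starting material
2 | butanoic acid | CCCC(=O)O | starting material
3 | 1-(2,4,6-trihydroxy-3-methylphenyl)butan-1-one | CCCC(=O)c1c(O)c(C)c(O)cc1O | intermediate
4 | 1-(2,6-dihydroxy-4-methoxy-3-methylphenyl)butan-1-one (aspidinol) | CCCC(=O)c1c(O)c(C)c(OC)cc1O | intermediate
5 | 1-[3-[chloro(methoxy)methyl]-2,6-dihydroxy-4-methoxy-5-methylphenyl]butan-1-one, racemic (not isolated) | CCCC(=O)c1c(O)c(C)c(OC)c(C(Cl)OC)c1O | intermediate
6 | 3-butanoyl-2,4-dihydroxy-6-methoxy-5-methylbenzaldehyde | CCCC(=O)c1c(O)c(C)c(OC)c(C=O)c1O | intermediate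
7 | methyl 3-oxopentanoate | CCC(=O)CC(=O)OC | starting material
8 | N-methoxy-N-methylacetamide | CON(C)C(C)=O | starting material
9 | dilithium dianion of 7, deprotonated at C2 and C4 (not isolated) | COC(=O)[CH-]C(=O)[CH-]C.[Li+].[Li+] | intermediate
10 | methyl 4-methyl-3,5-dioxohexanoate, racemic and labile at C4 | COC(=O)CC(=O)C(C)C(C)=O | intermediate
11 | 4-hydroxy-5,6-dimethyl-2H-pyran-2-one | CC1=C(C)C(O)=CC(=O)O1 | intermediate
12 | dilithium dianion of 11, deprotonated at the hydroxyl and at the C6 methyl (not isolated) | [CH2-]C1=C(C)C([O-])=CC(=O)O1.[Li+].[Li+] | intermediate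
13 | 4-hydroxy-5-methyl-6-(2-oxopropyl)-2H-pyran-2-one | CC(=O)CC1=C(C)C(O)=CC(=O)O1 | intermediate
14 | 3-[(3-butanoyl-2,4-dihydroxy-6-methoxy-5-methylphenyl)methylidene]-5-methyl-6-(2-oxopropyl)-2H-pyran-2,4(3H)-dione, alkene geometry not fixed (not isolated) | CCCC(=O)c1c(O)c(C)c(OC)c(C=C2C(=O)OC(CC(C)=O)=C(C)C2=O)c1O | intermediate
15 | 3-[(3-butanoyl-2,4-dihydroxy-6-methoxy-5-methylphenyl)methyl]-4-hydroxy-5-methyl-6-(2-oxopropyl)-2H-pyran-2-one | CCCC(=O)c1c(O)c(C)c(OC)c(CC2=C(O)C(C)=C(CC(C)=O)OC2=O)c1O | intermediate
16 | methyl 2-[(3-butanoyl-2,4-dihydroxy-6-methoxy-5-methylphenyl)methyl]-4-methyl-3,5,7-trioxooctanoate, magnesium chelate in the flask, mixture of labile diastereomers (not isolated) | CCCC(=O)c1c(O)c(C)c(OC)c(CC(C(=O)OC)C(=O)C(C)C(=O)CC(C)=O)c1O | intermediate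
17 | 2-acetyl-4-[(3-butanoyl-2,4-dihydroxy-6-methoxy-5-methylphenyl)methyl]-6-methylcyclohexane-1,3,5-trione, mixture of labile diastereomers (not isolated) | CCCC(=O)c1c(O)c(C)c(OC)c(CC2C(=O)C(C)C(=O)C(C(C)=O)C2=O)c1O | intermediate
18 | 1-[3-[(3-acetyl-2,4,6-trihydroxy-5-methylphenyl)methyl]-2,6-dihydroxy-4-methoxy-5-methylphenyl]butan-1-one (CNP0258463.0) | CCCC(=O)c1c(O)c(C)c(OC)c(Cc2c(O)c(C)c(O)c(C(C)=O)c2O)c1O | target

Total step count: 8. Longest linear sequence: 5 steps (1, 2, 3, 7, 8 or 4, 5, 6, 7, 8).

Steps most likely to fail:

Step 8. The opened chain may fragment (retro-Claisen loss of the acetyl end, or expulsion of the keto ester carbanion from the ring A phenoxide through a quinone methide), or the substrate may rest as the unreactive magnesium pyronate instead of folding. The fallback gives up the construction of ring B and sets out from 6 and 1, coming back at 18. Triol 1 would be acetylated (AcOH, BF3·OEt2, 80 °C) to 1-(2,4,6-trihydroxy-3-methylphenyl)ethan-1-one F1. Aldehyde 6 would be reduced (NaBH4, EtOH, 0 °C) to 1-[2,6-dihydroxy-3-(hydroxymethyl)-4-methoxy-5-methylphenyl]butan-1-one F2. F2, used at once, would alkylate the single free ring position of F1 through its quinone methide (TsOH cat., dioxane, 40 °C) in a Friedel–Crafts benzylation to give 18. F2 has no free ring position, so it cannot condense with itself at carbon.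

Step 7. Condensation of the electron-rich, doubly ortho-substituted aldehyde may be slow, which would let lactonisation of 14 onto the ring A phenol (to a coumarin) or addition of a second pyrone overtake the hydride transfer. The fallback avoids the carbonyl condensation and sets out from 4, coming back at 15. A Mannich reaction of 4 (aq CH2O, Me2NH, EtOH, rt) would give 1-[3-[(dimethylamino)methyl]-2,6-dihydroxy-4-methoxy-5-methylphenyl]butan-1-one F3. Heating F3 with pyrone 13 (dioxane, 90 °C) would release the quinone methide, which C3 of the pyrone would trap by Michael addition to give 15.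

Step 6. Proton transfer or O-acylation of the ambident pyronate may take the place of C-acylation at the methyl carbanion, and the dianion may be poorly soluble. The fallback replaces the acylation by an aldol addition and an oxidation and sets out from 11, coming back at 13. Dianion 12 would be added to acetaldehyde (THF, −78 °C) to give 4-hydroxy-6-(2-hydroxypropyl)-5-methyl-2H-pyran-2-one F4 (racemic), which would be oxidised (CrO3, aq H2SO4, acetone, 0 °C) to 13.

Further compounds

F1 | step 8 | 1-(2,4,6-trihydroxy-3-methylphenyl)ethan-1-one | CC(=O)c1c(O)c(C)c(O)cc1O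
F2 | step 8 | 1-[2,6-dihydroxy-3-(hydroxymethyl)-4-methoxy-5-methylphenyl]butan-1-one | CCCC(=O)c1c(O)c(C)c(OC)c(CO)c1O
F3 | step 7 | 1-[3-[(dimethylamino)methyl]-2,6-dihydroxy-4-methoxy-5-methylphenyl]butan-1-one | CCCC(=O)c1c(O)c(C)c(OC)c(CN(C)C)c1O
F4 | step 6 | 4-hydroxy-6-(2-hydroxypropyl)-5-methyl-2H-pyran-2-one, racemic | CC(O)CC1=C(C)C(O)=CC(=O)O1
A1 | direct plan | 1-(2,6-dihydroxy-4-methoxy-3-methylphenyl)butan-1-one (aspidinol) | CCCC(=O)c1c(O)c(C)c(OC)cc1O
A2 | direct plan | 1-(2,4,6-trihydroxy-3-methylphenyl)ethan-1-one | CC(=O)c1c(O)c(C)c(O)cc1O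
A3 | direct plan | bis(3-butanoyl-2,4-dihydroxy-6-methoxy-5-methylphenyl)methane | CCCC(=O)c1c(O)c(C)c(OC)c(Cc2c(OC)c(C)c(O)c(C(=O)CCC)c2O)c1O
A4 | direct plan | bis(3-acetyl-2,4,6-trihydroxy-5-methylphenyl)methane | CC(=O)c1c(O)c(C)c(O)c(Cc2c(O)c(C)c(O)c(C(C)=O)c2O)c1O
A5 | direct plan | 1-[2,6-dihydroxy-3-(hydroxymethyl)-4-methoxy-5-methylphenyl]butan-1-one | CCCC(=O)c1c(O)c(C)c(OC)c(CO)c1O
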